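The numbers of this flask were chosen freely; the flask was simulated.

Late in a run, what stands in a flask is what has survived, so I ask how long the complex with four exchanged stays exposed to what removes it. The set-ups, the questions and the steps are these:

| flask | starting complex | incoming ligand | leaving ligand | time | remark |
|---|---|---|---|---|---|
| ash | 0.097 M | 0.0485 M (fed, over 2.00 h) | 0.194 M | 2.5 h | all but incoming ligand at the start; incoming ligand goes in evenly over 2.00 h, the run ends at 2.5 h |
| larch | 0.097 M | 0.0485 M | 0.194 M | 2.5 h | everything together in a closed stirred flask, run for 2.5 h |
| birch | 0.097 M | 0.0485 M | 0.194 M |  | one stirred flow tank at steady state, fed with the mixture as stated, mean residence time 2.5 h |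
| cedar | 0.097 M | 0.0485 M | 0.194 M |  | a single well-mixed tank run continuously and read at steady state, 12.5 h in it on average |

- the stated concentrations are those of everything mixed, before any reaction; amounts are the same in each set-up
- the feed brings no volume worth counting
- run time (ash): 2.5 h

- the set-up with the highest share of complex with four exchanged in all that became complex with four exchanged or over-reaction product, at the outlet or at the end ("none" if the first two lie within 2 percentage points) (ash / larch / birch / cedar / none)
- share of complex with four exchanged in all that became complex with four exchanged or over-reaction product, at the outlet or at the end, ash
- share of complex with four exchanged in all that became complex with four exchanged or over-reaction product, at the outlet or at the end, larch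
- share of complex with four exchanged in all that became complex with four exchanged or over-reaction product, at the outlet or at the end, birch
- share of complex with four exchanged in all that became complex with four exchanged or over-reaction product, at the outlet or at the end, cedar

    starting complex + incoming ligand ⇌ leaving ligand + complex with one exchanged (K1 = 2.0, k1 = 0.84 M⁻¹ s⁻¹)
    complex with one exchanged + incoming ligand ⇌ leaving ligand + complex with two exchanged (K2 = 0.52, k2 = 0.81 M⁻¹ s⁻¹)
    complex with two exchanged + incoming ligand ⇌ leaving ligand + complex with three exchanged (K3 = 2.3, k3 = 0.092 M⁻¹ s⁻¹)
    complex with three exchanged + incoming ligand ⇌ leaving ligand + complex with four exchanged (K4 = 3.6, k4 = 0.049 M⁻¹ s⁻¹)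
    complex with four exchanged → over-reaction product (k5 = 4.8 × 10⁻⁴ s⁻¹)
    incoming ligand → decomposed reagent (k6 = 0.0017 s⁻¹)

I build the flask up one process at a time. With the exchange steps on their own, no over-reaction product forms, so the share of complex with four exchanged is 100 per cent.

Now I add the over-reaction step, first order in complex with four exchanged, at 4.8 × 10⁻⁴ s⁻¹. In a steady tank, over-reaction product is made at that constant times the concentration of complex with four exchanged, and it leaves at its own concentration over the mean residence time. Its concentration is therefore that constant times the residence time times the concentration of complex with four exchanged. For birch this product of rate constant and mean residence time is 4.32, and I call it the hold number. The share is one over one plus the hold number, which gives 18.8% for birch.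

Then I add the rest. Decomposition of the incoming ligand and the backward steps change how much complex with four exchanged a tank holds, but that amount cancels in the ratio, so the birch share stays where it was.

In the timed flasks these processes do count. Incoming ligand has a half-life of 0.11 h by decomposition alone, shorter than the run of 2.5 h, so the way back through the last exchange comes to run with little opposing it. The concentration that sets its order is that of the leaving ligand, charged at 0.194 M, more than the whole incoming charge of 0.0485 M. The way back is thus pseudo-first-order in complex with four exchanged, and it is faster than the over-reaction step. Together they drain that complex at 0.00312 s⁻¹, while over-reaction product stays. Of what drains, a fraction 0.154 ends as over-reaction product. So if a fraction e of that complex survives, the share is e over e plus that fraction times one minus e, with e the exponential of minus the drain times the time counted. Counted over the whole run, this gives <0.001% for larch. Counted from the end of dosing, it gives 2.32% for ash, a rough figure: I count no over-reaction product from before the end of dosing and let no incoming ligand linger after it. My choice is birch.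

The forecast names birch, with 0.8% for ash, below my figure, 0% for larch, 18.8% for birch and 4.42% for cedar, the tank shares holding “whatever the upstream chain does”.

The simulation gives birch, with 1.06% for ash, 0% for larch, 18.8% for birch and 4.42% for cedar.

Cedar is the second tank. Its hold number is 21.6, so the rule gives 4.42%, and the run reads 4.42%. Birch and cedar are read at steady state, which is rest by their setting. Ash is not at rest: its 1.06% at 2.5 h is a passing value. At ten times the time, 25.0 h, ash reads 0%, and larch, already at 0%, reads 0%.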